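**Strategy**

The pyran ring is disconnected at O1–C2 and at both C2–CH3 bonds, which leads back to a coumarin. The feature exploited is C2 of the chromene: a quaternary carbon bonded to O1 and two methyl groups and flanked by the cis C3=C4 bond, i.e. a lactone carbonyl carbon in disguise. In one operation, excess methyl Grignard reagent opens the lactone of an 8-prenyl-7-oxygenated coumarin and installs both methyl groups, and weak acid re-closes the ring as the 2,2-dimethyl-2H-pyran. The precursor is osthenol carrying its 7-OH as a THP acetal, so that no 7-phenoxide deactivates the lactone. The C6 aryl ketone chain is attached afterwards by formylation, Grignard addition and oxidation.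

Key step: step 5

Remark: 3-chloro-3-methylbut-1-yne and 4-(2-bromoethyl)phenol are taken as purchased materials; the racemic THP acetal carbon carried from step 4 into step 5 is a spectator stereocentre that is lost there.

**Route**

Step 1
Reactants: 1 7-hydroxycoumarin (umbelliferone); 2 3-chloro-3-methylbut-1-yne
Product: 3 7-[(2-methylbut-3-yn-2-yl)oxy]-2H-chromen-2-one
Conditions: K2CO3, KI (cat.), acetone (2% H2O), reflux
Reagents that add atoms: none
Why: Williamson-type O-alkylation of the acidic 7-phenoxide with the tertiary propargylic chloride (which reacts through its ionised propargyl–allenyl form, iodide assisting) is the standard entry to aryl 1,1-dimethylpropargyl ethers and leaves the lactone and the ring carbons untouched.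

Step 2
Reactants: 3 7-[(2-methylbut-3-yn-2-yl)oxy]-2H-chromen-2-one
Product: 4 7-[(2-methylbut-3-en-2-yl)oxy]-2H-chromen-2-one
Conditions: H2 (1 atm), Pd/CaCO3 poisoned with Pb(OAc)2, quinoline, EtOAc, rt, stopped after 1 equiv H2; concentrated below 30 °C
Reagents that add atoms: none
Why: Semi-hydrogenation of a terminal alkyne on lead-poisoned palladium should stop at the alkene and spare the conjugated C3=C4 bond of the lactone, and the product is kept cold because it rearranges easily.

Step 3
Reactants: 4 7-[(2-methylbut-3-en-2-yl)oxy]-2H-chromen-2-one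
Product: 5 7-hydroxy-8-(3-methylbut-2-en-1-yl)-2H-chromen-2-one (osthenol)
Conditions: PhNEt2, 130 °C, N2
Reagents that add atoms: none
Why: Aromatic Claisen rearrangement, in which the [3,3] shift delivers the allyl terminus to C8 (the ortho position favoured by the higher C7–C8 bond order of the coumarin) with allylic inversion that turns the 1,1-dimethylallyl group into a 3-methylbut-2-enyl group, followed by tautomerisation to the phenol.

Step 4
Reactants: 5 osthenol
Product: 6 8-(3-methylbut-2-en-1-yl)-7-(tetrahydro-2H-pyran-2-yloxy)-2H-chromen-2-one (racemic at the acetal carbon)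
Conditions: 3,4-dihydro-2H-pyran, PPTS (cat.), CH2Cl2, rt
Reagents that add atoms: 3,4-dihydro-2H-pyran, C1CCOC=C1
Why: Acid-catalysed acetalisation of the phenol (PPTS is too weak to cyclise the ortho-prenyl phenol) masks O7 as an ether so that it cannot become a phenoxide conjugated with the lactone carbonyl in step 5; the new acetal stereocentre is formed as a racemate and is not controlled.

Step 5
Reactants: 6 osthenol THP ether; 7 methylmagnesium bromide
Product: 11 2,2-dimethyl-8-(3-methylbut-2-en-1-yl)-2H-chromen-7-ol, via cis-enone phenoxide 8 (not isolated), via cis tertiary allylic alcohol 9 (not isolated), via THP-protected chromene 10 (not isolated)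
Conditions: MeMgBr (4 equiv), THF, 0 °C to rt; aq NH4Cl; then PPTS (cat.), MeOH, 40 °C
Reagents that add atoms: none
Why: The first MeMgBr adds to the lactone carbonyl and the hemiketal alkoxide collapses by cleaving the old O1–C2 bond to give the cis enone phenoxide 8, a second MeMgBr adds 1,2 to this ketone to give the tertiary allylic alkoxide 9, and after quench PPTS ionises the tertiary alcohol to an allyl cation (an O-protonated vinyl ortho-quinone methide) that the C8a hydroxyl captures at the tertiary terminus, forming the new O1–C2 bond. The closest known reaction type is the conversion of coumarins into 2,2-dimethyl-2H-chromenes by methyl Grignard addition and acid-mediated cyclodehydration. The pyran ring closes in a 6-endo sense on the allyl cation, equivalent to an oxa-6π electrocyclisation of the cis vinyl quinone methide, and the same acid then exchanges the THP acetal of 10 to methanol. No stereocentre is created, and the racemic acetal centre is removed. The step needs carbonyl (1,2) rather than conjugate (1,4) attack and an acid that spares the prenyl olefin and the new C3=C4 bond: the THP ether prevents a 7-phenoxide from deactivating C2 through the C4a–C4=C3 conjugation path, an excess of the hard Grignard reagent at 0 °C favours direct addition, the lactone ring guarantees the cis geometry required for closure, and PPTS is too weak to protonate a trisubstituted alkene.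

Step 6
Reactants: 11 2,2-dimethyl-8-(3-methylbut-2-en-1-yl)-2H-chromen-7-ol
Product: 13 7-hydroxy-2,2-dimethyl-8-(3-methylbut-2-en-1-yl)-2H-chromene-6-carbaldehyde, via salicyl alcohol 12 (not isolated)
Conditions: MgCl2, Et3N, (CH2O)n, THF, reflux; cold aq NH4Cl work-up
Reagents that add atoms: paraformaldehyde (as formaldehyde), C=O
Why: Magnesium-mediated ortho-formylation (Casnati–Skattebøl reaction), in which the magnesium phenoxide delivers formaldehyde to C6, the only free ortho position, and the chelated salicyl alcohol 12 is oxidised by a second formaldehyde through hydride transfer, all under basic conditions that spare the chromene and prenyl olefins.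

Step 7
Reactants: 14 4-(2-bromoethyl)phenol
Product: 15 [4-(2-bromoethyl)phenoxy](tert-butyl)dimethylsilane
Conditions: TBSCl, imidazole, CH2Cl2, 0 °C to rt
Reagents that add atoms: tert-butyldimethylsilyl chloride, CC(C)(C)[Si](C)(C)Cl
Why: Standard silylation of a phenol, which removes the acidic proton before Grignard formation while the primary bromide stays intact.

Step 8
Reactants: 15 [4-(2-bromoethyl)phenoxy](tert-butyl)dimethylsilane; 13 7-hydroxy-2,2-dimethyl-8-(3-methylbut-2-en-1-yl)-2H-chromene-6-carbaldehyde
Product: 17 6-{3-[4-(tert-butyldimethylsilyloxy)phenyl]-1-hydroxypropyl}-2,2-dimethyl-8-(3-methylbut-2-en-1-yl)-2H-chromen-7-ol (racemic), via arylethyl Grignard reagent 16 (not isolated)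
Conditions: 15 (2.5 equiv), Mg, I2 (cat.), THF, 40 °C; then 13, THF, 0 °C to rt; aq NH4Cl
Reagents that add atoms: none
Why: Grignard formation from the primary bromide and 1,2-addition to the aldehyde, with the first equivalent spent on deprotonating the phenol (hence the excess); the carbinol stereocentre forms as a racemate without control and is erased in step 9.

Step 9
Reactants: 17 racemic carbinol
Product: 18 3-[4-(tert-butyldimethylsilyloxy)phenyl]-1-[7-hydroxy-2,2-dimethyl-8-(3-methylbut-2-en-1-yl)-2H-chromen-6-yl]propan-1-one
Conditions: MnO2 (activated, excess), CH2Cl2, rt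
Reagents that add atoms: none
Why: Activated MnO2 oxidises benzylic carbinols selectively, the product ketone is stabilised by a hydrogen bond to the 7-OH, and the isolated prenyl olefin and the silyl ether should not react.

Step 10
Reactants: 18 silyl-protected ketone
Product: 19 1-[7-hydroxy-2,2-dimethyl-8-(3-methylbut-2-en-1-yl)-2H-chromen-6-yl]-3-(4-hydroxyphenyl)propan-1-one (target)
Conditions: TBAF, AcOH, THF, 0 °C
Reagents that add atoms: none
Why: Fluoride cleaves the aryl silyl ether, and the acetic acid buffer keeps the medium near neutral for the ortho-hydroxy ketone and the chromene.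

**Compound list**

1 | 7-hydroxycoumarin (umbelliferone) | O=C1C=Cc2ccc(O)cc2O1 | starting material
2 | 3-chloro-3-methylbut-1-yne | CC(C)(Cl)C#C | starting material
3 | 7-[(2-methylbut-3-yn-2-yl)oxy]-2H-chromen-2-one | O=C1C=Cc2ccc(OC(C)(C)C#C)cc2O1 | intermediate
4 | 7-[(2-methylbut-3-en-2-yl)oxy]-2H-chromen-2-one | O=C1C=Cc2ccc(OC(C)(C)C=C)cc2O1 | intermediate
5 | 7-hydroxy-8-(3-methylbut-2-en-1-yl)-2H-chromen-2-one (osthenol) | CC(C)=CCc1c(O)ccc2C=CC(=O)Oc12 | intermediate
6 | 8-(3-methylbut-2-en-1-yl)-7-(tetrahydro-2H-pyran-2-yloxy)-2H-chromen-2-one, racemic at the acetal carbon | CC(C)=CCc1c(OC2CCCCO2)ccc2C=CC(=O)Oc12 | intermediate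
7 | methylmagnesium bromide | C[Mg]Br | starting material
8 | (Z)-4-[2-hydroxy-3-(3-methylbut-2-en-1-yl)-4-(tetrahydro-2H-pyran-2-yloxy)phenyl]but-3-en-2-one, present as its magnesium phenoxide, racemic acetal, not isolated | CC(=O)/C=C\c1ccc(OC2CCCCO2)c(CC=C(C)C)c1O | intermediate
9 | (Z)-4-[2-hydroxy-3-(3-methylbut-2-en-1-yl)-4-(tetrahydro-2H-pyran-2-yloxy)phenyl]-2-methylbut-3-en-2-ol, racemic acetal, not isolated | CC(C)(O)/C=C\c1ccc(OC2CCCCO2)c(CC=C(C)C)c1O | intermediate
10 | 2-{[2,2-dimethyl-8-(3-methylbut-2-en-1-yl)-2H-chromen-7-yl]oxy}tetrahydro-2H-pyran, racemic acetal, not isolated | CC(C)=CCc1c(OC2CCCCO2)ccc2C=CC(C)(C)Oc12 | intermediate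
11 | 2,2-dimethyl-8-(3-methylbut-2-en-1-yl)-2H-chromen-7-ol | CC(C)=CCc1c(O)ccc2C=CC(C)(C)Oc12 | intermediate
12 | 6-(hydroxymethyl)-2,2-dimethyl-8-(3-methylbut-2-en-1-yl)-2H-chromen-7-ol, as its magnesium salt, not isolated | CC(C)=CCc1c(O)c(CO)cc2C=CC(C)(C)Oc12 | intermediate
13 | 7-hydroxy-2,2-dimethyl-8-(3-methylbut-2-en-1-yl)-2H-chromene-6-carbaldehyde | CC(C)=CCc1c(O)c(C=O)cc2C=CC(C)(C)Oc12 | intermediate
14 | 4-(2-bromoethyl)phenol | Oc1ccc(CCBr)cc1 | starting material
15 | [4-(2-bromoethyl)phenoxy](tert-butyl)dimethylsilane | CC(C)(C)[Si](C)(C)Oc1ccc(CCBr)cc1 | intermediate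
16 | {2-[4-(tert-butyldimethylsilyloxy)phenyl]ethyl}magnesium bromide, not isolated | CC(C)(C)[Si](C)(C)Oc1ccc(CC[Mg]Br)cc1 | intermediate
17 | 6-{3-[4-(tert-butyldimethylsilyloxy)phenyl]-1-hydroxypropyl}-2,2-dimethyl-8-(3-methylbut-2-en-1-yl)-2H-chromen-7-ol, racemic | CC(C)=CCc1c(O)c(C(O)CCc2ccc(O[Si](C)(C)C(C)(C)C)cc2)cc2C=CC(C)(C)Oc12 | intermediate
18 | 3-[4-(tert-butyldimethylsilyloxy)phenyl]-1-[7-hydroxy-2,2-dimethyl-8-(3-methylbut-2-en-1-yl)-2H-chromen-6-yl]propan-1-one | CC(C)=CCc1c(O)c(C(=O)CCc2ccc(O[Si](C)(C)C(C)(C)C)cc2)cc2C=CC(C)(C)Oc12 | intermediate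
19 | 1-[7-hydroxy-2,2-dimethyl-8-(3-methylbut-2-en-1-yl)-2H-chromen-6-yl]-3-(4-hydroxyphenyl)propan-1-one (no stereocentre) | CC(C)=CCc1c(O)c(C(=O)CCc2ccc(O)cc2)cc2C=CC(C)(C)Oc12 | target

**Step count**

Total: 10 steps. Longest linear sequence: 9 steps (steps 1–6 and 8–10); step 7 is the one-step side branch.

**Steps most likely to fail**

Step 5. What may go wrong: methyl delivery to C4 in conjugate fashion, enolisation of the ring-opened methyl ketone before the second addition, or acid-promoted solvent addition to the electron-rich chromene during closure. Fallback: the lactone-to-pyran conversion is given up and the pyran is built by an aryl propargyl ether rearrangement. It sets out from chloroalkyne 2 and rejoins the route at aldehyde 13, so steps 5 and 6 are both bypassed. Purchased 2,4-dihydroxybenzaldehyde is C-alkylated at C3 with 1-bromo-3-methylbut-2-ene in aqueous KOH at 0 °C to give 2,4-dihydroxy-3-(3-methylbut-2-en-1-yl)benzaldehyde F1; O-alkylation and attack at C5 compete, which makes this the weak point of the detour. The 4-OH of F1, the one not held in the hydrogen bond to the aldehyde, is etherified with 2 (K2CO3, KI, acetone, reflux) to give 2-hydroxy-4-[(2-methylbut-3-yn-2-yl)oxy]-3-(3-methylbut-2-en-1-yl)benzaldehyde F2. Heating F2 in PhNEt2 at 180 °C should bring about the propargyl Claisen shift to C5 (the only open ortho position), a 1,5-hydrogen shift and oxa-6π closure, giving 13.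

Step 9. What may go wrong: oxidation of the free, electron-rich phenol (ortho-quinone methide formation from the ortho-hydroxybenzyl alcohol, or oxidative coupling) in competition with oxidation of the carbinol. Fallback: the carbinol is avoided by raising C6 to the nitrile level without an oxidant. It sets out from aldehyde 13 and rejoins at ketone 18, replacing steps 8 and 9. Condensation of 13 with NH2OH·HCl and NaOAc in EtOH gives the (E)-oxime of 13 F3. PPh3 and DIAD in THF dehydrate F3, directly or through the 1,2-benzisoxazole fused across C6–C7 of the chromene F4 (not isolated), which Et3N opens by Kemp elimination, to give 7-hydroxy-2,2-dimethyl-8-(3-methylbut-2-en-1-yl)-2H-chromene-6-carbonitrile F5. Grignard reagent 16 (3 equiv, THF, reflux) adds to the nitrile of the magnesium phenoxide to give the ortho-hydroxyaryl ketimine F6 (not isolated), which cold aqueous citric acid hydrolyses to 18.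

Step 2. What may go wrong: over-reduction of the new alkene to the saturated tert-pentyl ether, or premature sigmatropic shift on the catalyst surface. Fallback: the allyl ether is made directly by palladium-catalysed O-allylation (Tsuji–Trost reaction). It sets out from umbelliferone 1 and rejoins at ether 4, which also makes step 1 unnecessary. Purchased 2-methylbut-3-en-2-ol is converted (n-BuLi, then Boc2O, THF, 0 °C) into tert-butyl 2-methylbut-3-en-2-yl carbonate F7. Compound 1 is then allylated with F7 under catalysis by the zerovalent palladium complex Pd(PPh3)4 (THF, 0 °C to rt); attack of the phenoxide at the more substituted terminus of the 1,1-dimethylallyl palladium intermediate should give 4 with loss of CO2 and tert-butanol.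

**Further compounds**

F1 | step 5 | 2,4-dihydroxy-3-(3-methylbut-2-en-1-yl)benzaldehyde | CC(C)=CCc1c(O)ccc(C=O)c1O
F2 | step 5 | 2-hydroxy-4-[(2-methylbut-3-yn-2-yl)oxy]-3-(3-methylbut-2-en-1-yl)benzaldehyde | CC(C)=CCc1c(OC(C)(C)C#C)ccc(C=O)c1O
F3 | step 9 | (E)-7-hydroxy-2,2-dimethyl-8-(3-methylbut-2-en-1-yl)-2H-chromene-6-carbaldehyde oxime | CC(C)=CCc1c(O)c(/C=N/O)cc2C=CC(C)(C)Oc12
F4 | step 9 | 1,2-benzisoxazole formed by N–O7 ring closure of F3 (isoxazole fused across C6–C7 of the chromene), not isolated | CC(C)=CCc1c2oncc2cc2C=CC(C)(C)Oc12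
F5 | step 9 | 7-hydroxy-2,2-dimethyl-8-(3-methylbut-2-en-1-yl)-2H-chromene-6-carbonitrile | CC(C)=CCc1c(O)c(C#N)cc2C=CC(C)(C)Oc12
F6 | step 9 | 6-{3-[4-(tert-butyldimethylsilyloxy)phenyl]propanimidoyl}-2,2-dimethyl-8-(3-methylbut-2-en-1-yl)-2H-chromen-7-ol, not isolated | CC(C)=CCc1c(O)c(C(=N)CCc2ccc(O[Si](C)(C)C(C)(C)C)cc2)cc2C=CC(C)(C)Oc12
F7 | step 2 | tert-butyl 2-methylbut-3-en-2-yl carbonate | CC(C)(C)OC(=O)OC(C)(C)C=C
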